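**Retrosynthetic overview** (germacrane numbering: ring C1–C10, ester carbon C14 on C10, methyl C15 on C4, arm C11–C12 on C7)

- Feature: the ester-bearing alkene carbon C10 lies across the ten-membered ring from the oxygenated C6. A temporary C6–C10 bond turns the ring into a cyclopentane (C6–C7–C8–C9–C10) fused to a cycloheptene (C10–C1–C2–C3–C4–C5–C6). This bicycle is a β-hydroxy ester with a leaving group on C1.
- Target ⇐ C9 acetylation, α-methylenation, oxidative C6–O–C12 lactonisation, C4=C5 epoxidation, and an Evans–Tishchenko step that sets C6 and delivers the C8 epoxyangelate ⇐ ten-membered 6-oxo-4-ene ⇐ fragmentation of the 5–7 bicycle.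
- Bicycle ⇐ mesylation, C1–OH-directed C2=C3 epoxidation, CBS reduction, silylative opening of the C3–O–C6 bridge ⇐ oxa-bridged tricycle ⇐ double closure (C10→C6, then C2→C3) of a β-keto ester onto the 2,5-dimethoxylated furan.
- Building blocks: (R)-glyceraldehyde acetonide (C7–C9), a Wittig ylide (C11, C12), 3-methylfuran (C3–C6, C15), 2,2,6-trimethyl-1,3-dioxin-4-one (C2, C1, C10, C14), methyl angelate (C8 ester).
- Ring order: cyclopentane, oxa-bridged seven-membered ring, ten-membered ring (by bond cleavage), then the C4–C5 oxirane and the γ-lactone.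

Key step: step 18

Remark on the chemistry: the acetal carbons C3/C6 of 18–21, C3 of 22, C10 of 20, C12 of 39 and C11 of 41/42 are converging epimer mixtures and are drawn without configuration. The bicycle is planned trans-fused (O6 cis to C1). C1, C6 and C10 all become trigonal in step 18.

**Step 1**
Reactants: 1 (R)-2,2-dimethyl-1,3-dioxolane-4-carbaldehyde; 2 methyl (triphenylphosphoranylidene)acetate
Product: 3 methyl (Z)-3-[(4S)-2,2-dimethyl-1,3-dioxolan-4-yl]prop-2-enoate
Conditions: MeOH, 0 °C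
Reagents that add atoms: none
Why: Wittig olefination of an α-alkoxy aldehyde with a stabilised ylide in methanol is Z-selective, and C8 comes unchanged from the chiral pool.

**Step 2**
Reactants: 3 methyl (Z)-3-[(4S)-2,2-dimethyl-1,3-dioxolan-4-yl]prop-2-enoate; 4 3-methylfuran
Product: 7 methyl (3R)-3-[(4S)-2,2-dimethyl-1,3-dioxolan-4-yl]-3-(4-methylfuran-2-yl)propanoate, via (4-methylfuran-2-yl)lithium 5 (not isolated), via lithium bis(4-methylfuran-2-yl)cuprate 6 (not isolated)
Conditions: 2,2,6,6-tetramethylpiperidine, n-BuLi, THF, −78 → 0 °C, then 4; CuI, Et2O/THF, −40 °C; 3, −78 → −30 °C; aq NH4Cl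
Reagents that add atoms: none
Why: The hindered lithium amide removes the α-proton remote from the methyl group (as known for 3-methylthiophene), and the Gilman cuprate adds 1,4 to the Z-enoate, whose A1,3 strain holds H8 in the alkene plane so that attack anti to the C8–C9 bond sets C7 with furyl syn to O8.

**Step 3**
Reactants: 7 methyl (3R)-3-[(4S)-2,2-dimethyl-1,3-dioxolan-4-yl]-3-(4-methylfuran-2-yl)propanoate
Product: 8 (3R)-3-[(4S)-2,2-dimethyl-1,3-dioxolan-4-yl]-3-(4-methylfuran-2-yl)propan-1-ol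
Conditions: LiAlH4, Et2O, 0 °C; H2O, aq NaOH
Reagents that add atoms: none
Why: Hydride reduction of the ester puts the C11–C12 arm at the alcohol level, so that neither O6 nor O8 (which is cis to the arm) can lactonise onto it later, and no stereocentre is touched.

**Step 4**
Reactants: 8 (3R)-3-[(4S)-2,2-dimethyl-1,3-dioxolan-4-yl]-3-(4-methylfuran-2-yl)propan-1-ol
Product: 9 PMB ether of 8 (O12-PMB)
Conditions: NaH, PMBCl, Bu4NI (cat.), THF/DMF, 0 °C → rt
Reagents that add atoms: 4-methoxybenzyl chloride, COc1ccc(CCl)cc1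
Why: Williamson etherification installs a group that is stable to fluoride, base and silyl triflates and is removed oxidatively under neutral conditions.

**Step 5**
Reactants: 9 PMB ether of 8
Product: 10 8,9-diol (C8 secondary OH, C9 primary OH)
Conditions: AcOH/H2O/THF (4:1:1), 45 °C
Reagents that add atoms: none
Why: Acid hydrolysis of the terminal isopropylidene acetal frees O8 and O9 under conditions that the 2,4-dialkylfuran and the PMB ether tolerate.

**Step 6**
Reactants: 10 8,9-diol
Product: 11 8,9-bis(triethylsilyl) ether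
Conditions: TESCl, imidazole, DMAP (cat.), CH2Cl2, 0 °C → rt
Reagents that add atoms: chlorotriethylsilane, CC[Si](Cl)(CC)CC
Why: Exhaustive silylation leaves a non-chelating and later most labile silyl ether on O8 and prepares the direct oxidation at C9.

**Step 7**
Reactants: 11 8,9-bis(triethylsilyl) ether
Product: 12 C9 aldehyde with 8-OTES
Conditions: (COCl)2, DMSO, CH2Cl2, −78 → −30 °C; Et3N, −78 °C → rt
Reagents that add atoms: none
Why: Under Swern conditions a primary triethylsilyl ether is cleaved by the chlorosulfonium salt and oxidised directly to the aldehyde, while the secondary silyl ether survives.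

**Step 8**
Reactants: 13 2,2,6-trimethyl-4H-1,3-dioxin-4-one
Product: 14 5-iodo-2,2,6-trimethyl-4H-1,3-dioxin-4-one
Conditions: NIS, AcOH, rt, dark
Reagents that add atoms: N-iodosuccinimide, O=C1CCC(=O)N1I
Why: Electrophilic iodination occurs at the nucleophilic C5 of the vinylogous ester, which is the future C10.

**Step 9**
Reactants: 12 C9 aldehyde with 8-OTES; 14 5-iodo-2,2,6-trimethyl-4H-1,3-dioxin-4-one
Product: 16 C9 carbinol bearing the dioxinone at C10 (8,9-anti), via dioxinonylmagnesium chloride 15 (not isolated)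
Conditions: iPrMgCl, THF, −30 °C; then 12, −78 → −30 °C; aq NH4Cl
Reagents that add atoms: none
Why: Iodine–magnesium exchange gives the known 5-magnesiated dioxinone, a masked acetoacetate α-anion that has no acidic C10–H and so cannot lose O9 by β-elimination, and its Felkin–Anh addition to the α-silyloxy aldehyde sets C9 anti to O8.

**Step 10**
Reactants: 16 C9 carbinol bearing the dioxinone at C10
Product: 17 9-OTBS ether
Conditions: TBSOTf, 2,6-lutidine, CH2Cl2, −78 → 0 °C
Reagents that add atoms: tert-butyldimethylsilyl triflate, CC(C)(C)[Si](C)(C)OS(=O)(=O)C(F)(F)F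
Why: Silyl triflate silylation of the hindered alcohol differentiates O9 (robust TBS) from O8 (labile TES) for the end game.

**Step 11**
Reactants: 17 9-OTBS ether
Product: 18 2,5-dimethoxy-2,5-dihydrofuran (C6 ketal, C3 acetal)
Conditions: Br2 (1.0 equiv), Na2CO3, MeOH/CH2Cl2, −78 → −40 °C
Reagents that add atoms: methanol, CO
Why: Clauson-Kaas-type bromine/methanol oxidation of the furan, by far the most electron-rich π-system present, makes C6 and C3 electrophilic, so the ester-bearing C10 can act as a nucleophile instead of having to carry an oxyallyl cation.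

**Step 12**
Reactants: 18 2,5-dimethoxy-2,5-dihydrofuran
Product: 20 methyl β-keto ester (C14–C10–C1–C2 unit unmasked), via acylketene 19 (not isolated)
Conditions: toluene/MeOH (10:1), 110 °C, sealed tube
Reagents that add atoms: methanol, CO
Why: Thermal retro-hetero-Diels–Alder loss of acetone from the dioxinone and trapping of the acylketene by methanol releases the β-keto ester under neutral conditions, which avoids β-elimination of O9.

**Step 13**
Reactants: 20 methyl β-keto ester
Product: 23 oxa-bridged tricyclic β-keto ester (bonds C6–C10 and C2–C3; C3–O–C6 bridge), via β-keto ester silyl enol ether 21 (not isolated), via spirocyclic methyl ketone 22 (not isolated)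
Conditions: TMSOTf (2.5 equiv), Et3N (3 equiv), CH2Cl2, −78 → −20 °C
Reagents that add atoms: none
Why: This is in situ enol silane formation followed by Mukaiyama-type alkylation with oxocarbenium ions, the intramolecular form of the Lewis-acid (3+4) annulation of 1,4-dicarbonyl surrogates with β-keto ester bis-nucleophiles: the C6 ketal ionises first and is taken by C10 (five-membered closure), then the methyl ketone enol silane C2 takes the C3 acetal; A1,3 strain about C9–C10=C1 (H9 in the enol plane) places the ester cis to O9, and a cyclopentane can span C6 and C10 of the new pyranone only through the axial C10 position, so that C1 is cis to O6 with the arm, O8 and O9 on the convex face.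

**Step 14**
Reactants: 23 oxa-bridged tricyclic β-keto ester
Product: 24 trans-fused bicyclo[5.3.0] 2,4-dien-1-one with C6–OTMS
Conditions: TMSOTf, Et3N, CH2Cl2, 0 °C → rt
Reagents that add atoms: trimethylsilyl triflate, C[Si](C)(C)OS(=O)(=O)C(F)(F)F
Why: With C10 quaternary the ketone enolises only towards C2, and silyl activation of the bridge oxygen drives β-elimination of the C3–O bond (the known silylative opening of 8-oxabicyclo[3.2.1]oct-6-en-3-ones), so O6 is never a free alkoxide beside the β-keto ester and premature retro-aldol cleavage is avoided.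

**Step 15**
Reactants: 24 trans-fused bicyclo[5.3.0] 2,4-dien-1-one
Product: 25 (1S)-dienol
Conditions: (R)-Me-CBS (0.2 equiv), catecholborane, toluene, −78 → −40 °C; MeOH, aq NaHCO3
Reagents that add atoms: none
Why: In this CBS 1,2-reduction the quaternary C10 is the large and the C2 alkenyl the small ketone substituent, so the (R)-catalyst sets C1 by reagent control with O1 cis to C9 and trans to the ester.

**Step 16**
Reactants: 25 (1S)-dienol
Product: 26 cis-2,3-epoxy-1-ol
Conditions: VO(acac)2 (cat.), t-BuOOH, CH2Cl2, 0 °C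
Reagents that add atoms: tert-butyl hydroperoxide, CC(C)(C)OO
Why: Hydroxyl-directed vanadium epoxidation of a cyclic allylic alcohol delivers oxygen syn to O1 and only to the allylic C2=C3 bond (O6 is silylated), which sets C2 and C3, avoids basic peroxide on a non-enolisable β-keto ester, and puts the oxirane oxygen on the same face as O6.

**Step 17**
Reactants: 26 cis-2,3-epoxy-1-ol
Product: 27 fragmentation precursor: C1 mesylate, C2–C3 epoxide, C4=C5, C6–OTMS, C10 methyl ester
Conditions: MsCl, Et3N, CH2Cl2, −20 → 0 °C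
Reagents that add atoms: methanesulfonyl chloride, CS(=O)(=O)Cl
Why: Sulfene-type mesylation works on the neopentyl secondary alcohol, and the cis epoxy alcohol cannot undergo Payne rearrangement.

**Step 18**
Reactants: 27 fragmentation precursor
Product: 29 ten-membered 6-oxo-4-ene with C2–C3 epoxide and C1=C10 enoate, via C6 ammonium alkoxide 28 (not isolated)
Conditions: TBAF (1.05 equiv, dried), THF, −78 → −40 °C; pH 7 buffer
Reagents that add atoms: none
Why: Fluoride removes the tertiary trimethylsilyl group much faster than the TES and TBS ethers, and alkoxide 28 pushes into the C6–C10 bond, which is antiperiplanar to C1–OMs, so C6=O and C1=C10 form as mesylate leaves; because C10 carries the ester the same outcome can arise stepwise by retro-aldol to the ester enolate and E1cB loss of mesylate. The closest known reaction types are the Grob/Wharton fragmentation of 1,3-diol monosulfonates and the retro-aldol ring expansion of bicyclic β-hydroxy esters. The ten-membered ring is not closed end to end but appears when the bond shared by the cyclopentane (C6–C7–C8–C9–C10) and the cycloheptene (C10–C1–C2–C3–C4–C5–C6) is cut. No stereocentre is created; the alkene geometry follows from the mesylate being cis to C9 on the seven-membered ring, which puts C2 and C9 on the same side of C1=C10 (ester anti to C2), and this is also the more stable enoate if the enolate pathway operates. The step needs mesylate rather than the C9 silyloxy group to leave (sulfonate against silanolate leaving ability), no attack of O6 on the allylic epoxide carbon C3 (excluded because O6 and the oxirane oxygen share one face, so backside approach is impossible) and no lactonisation (the arm is an ether). One equivalent of fluoride, low temperature and a buffered quench protect the β-silyloxy ketone from loss of O8 and the cis-divinyl oxirane unit from Cope rearrangement.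

**Step 19**
Reactants: 29 ten-membered 6-oxo-4-ene
Product: 30 8-hydroxy-6-ketone
Conditions: Et3N·3HF, THF, 0 °C
Reagents that add atoms: none
Why: Mild fluoride cleaves the secondary TES ether selectively over the hindered TBS ether, and the oxirane, flanked by two electron-poor alkenes, tolerates the weakly acidic medium.

**Step 20**
Reactants: 31 methyl angelate
Product: 32 (Z)-2-methylbut-2-en-1-ol
Conditions: LiAlH4, Et2O, 0 °C; H2O, aq NaOH
Reagents that add atoms: none
Why: 1,2-Reduction of the enoate keeps the Z geometry.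

**Step 21**
Reactants: 32 (Z)-2-methylbut-2-en-1-ol
Product: 33 (2R,3S)-2,3-epoxy-2-methylbutan-1-ol
Conditions: Ti(OiPr)4 (cat.), D-(−)-diethyl tartrate (cat.), t-BuOOH, 4 Å MS, CH2Cl2, −20 °C
Reagents that add atoms: tert-butyl hydroperoxide, CC(C)(C)OO
Why: In the Sharpless asymmetric epoxidation the D-(−)-tartrate catalyst attacks the face opposite to the one that gives (2S)-epoxy alcohols with L-(+)-tartrate, which sets both side-chain stereocentres.

**Step 22**
Reactants: 33 (2R,3S)-2,3-epoxy-2-methylbutan-1-ol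
Product: 34 (2S,3S)-2,3-epoxy-2-methylbutanal
Conditions: TEMPO (cat.), PhI(OAc)2, CH2Cl2, 0 °C → rt; short-path distillation
Reagents that add atoms: none
Why: Oxoammonium oxidation stops at the aldehyde, and the quaternary α-carbon cannot epimerise.

**Step 23**
Reactants: 30 8-hydroxy-6-ketone; 34 (2S,3S)-2,3-epoxy-2-methylbutanal
Product: 36 (6R)-alcohol carrying the C8 epoxyangelate, via C8 hemiacetal 35 (not isolated)
Conditions: 34 (4 equiv), SmI2 (0.3 equiv, premixed with 34), THF, −10 °C
Reagents that add atoms: none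
Why: In the Evans–Tishchenko reaction the samarium-bound C8 hemiacetal delivers its hydride intramolecularly to C6 and gives the 1,3-anti diol monoester, so C6 is set against the Felkin–Anh bias of external hydrides (which would give the 6-epimer) and the C8 ester is installed regiospecifically in the same step.

**Step 24**
Reactants: 36 (6R)-alcohol carrying the C8 epoxyangelate
Product: 37 4,5-epoxy-6-ol
Conditions: mCPBA, NaHCO3, CH2Cl2, 0 °C
Reagents that add atoms: 3-chloroperbenzoic acid, O=C(OO)c1cccc(Cl)c1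
Why: In this Henbest-type hydrogen-bond-directed epoxidation of the only electron-rich alkene, A1,3 strain in the Z-allylic alcohol holds H6 in the alkene plane, so oxygen arrives from the O6-bearing peripheral face (threo, trans in the ring sense) and sets C4 and C5.

**Step 25**
Reactants: 37 4,5-epoxy-6-ol
Product: 38 6,12-diol
Conditions: DDQ, CH2Cl2/pH 7 buffer, 0 °C
Reagents that add atoms: none
Why: Oxidative PMB cleavage is neutral and spares both oxiranes, the esters and the TBS ether.

**Step 26**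
Reactants: 38 6,12-diol
Product: 40 trans-fused 6,12-γ-lactone, via γ-lactol 39 (not isolated)
Conditions: TEMPO (0.2 equiv), PhI(OAc)2 (2.5 equiv), CH2Cl2, rt
Reagents that add atoms: none
Why: Oxoammonium oxidation takes the primary alcohol first, the aldehyde is captured by O6 as the five-membered lactol and oxidised on to the lactone, and O8 and O9 are blocked so only the 6,12-olide can form.

**Step 27**
Reactants: 40 trans-fused 6,12-γ-lactone
Product: 43 α-methylene-γ-lactone with 9-OTBS, via Mannich base 41 (not isolated), via methiodide 42 (not isolated)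
Conditions: LDA (1.1 equiv), THF, −78 °C; Me2N=CH2 I; then MeI, CH2Cl2/MeOH, rt; aq NaHCO3
Reagents that add atoms: N,N-dimethylmethyleneiminium iodide, C[N+](C)=C.[I-]
Why: In this Eschenmoser methylenation C11 is the only enolisable position, because the epoxyangelate has no α-hydrogen and no acetate is present yet, and quaternisation followed by β-elimination gives the exocyclic alkene.

**Step 28**
Reactants: 43 α-methylene-γ-lactone with 9-OTBS
Product: 44 C9 alcohol
Conditions: Et3N·3HF, MeCN, rt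
Reagents that add atoms: none
Why: The nearly neutral amine–HF reagent removes the TBS ether without opening the oxiranes or adding to the α-methylene lactone, and the hindered C8 ester is slow to migrate.

**Step 29**
Reactants: 44 C9 alcohol
Product: 45 target CNP0077535.3
Conditions: Ac2O, pyridine, DMAP (cat.), CH2Cl2, 0 °C
Reagents that add atoms: acetic anhydride, CC(=O)OC(C)=O
Why: DMAP-catalysed acetylation of the single free hydroxyl completes the target without touching any stereocentre.

**Compound list**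

1 | (R)-2,2-dimethyl-1,3-dioxolane-4-carbaldehyde | O=C[C@@H]1OC(C)(C)OC1 | starting material
2 | methyl (triphenylphosphoranylidene)acetate | COC(=O)C=P(c1ccccc1)(c1ccccc1)c1ccccc1 | starting material
3 | methyl (Z)-3-[(4S)-2,2-dimethyl-1,3-dioxolan-4-yl]prop-2-enoate | COC(=O)/C=C\[C@@H]1OC(C)(C)OC1 | intermediate
4 | 3-methylfuran | Cc1ccoc1 | starting material
5 | (4-methylfuran-2-yl)lithium | [Li]c1cc(C)co1 | intermediate
6 | lithium bis(4-methylfuran-2-yl)cuprate | [Li+].Cc1coc([Cu-]c2cc(C)co2)c1 | intermediate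
7 | methyl (3R)-3-[(4S)-2,2-dimethyl-1,3-dioxolan-4-yl]-3-(4-methylfuran-2-yl)propanoate | COC(=O)C[C@@H](c1cc(C)co1)[C@@H]1OC(C)(C)OC1 | intermediate
8 | (3R)-3-[(4S)-2,2-dimethyl-1,3-dioxolan-4-yl]-3-(4-methylfuran-2-yl)propan-1-ol | OCC[C@@H](c1cc(C)co1)[C@@H]1OC(C)(C)OC1 | intermediate
9 | PMB ether of 8 | COc1ccc(COCC[C@@H](c2cc(C)co2)[C@@H]2OC(C)(C)OC2)cc1 | intermediate
10 | 8,9-diol | COc1ccc(COCC[C@@H](c2cc(C)co2)[C@H](O)CO)cc1 | intermediate
11 | 8,9-bis(triethylsilyl) ether | COc1ccc(COCC[C@@H](c2cc(C)co2)[C@H](O[Si](CC)(CC)CC)CO[Si](CC)(CC)CC)cc1 | intermediate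
12 | C9 aldehyde with 8-OTES | COc1ccc(COCC[C@@H](c2cc(C)co2)[C@H](O[Si](CC)(CC)CC)C=O)cc1 | intermediate
13 | 2,2,6-trimethyl-4H-1,3-dioxin-4-one | CC1=CC(=O)OC(C)(C)O1 | starting material
14 | 5-iodo-2,2,6-trimethyl-4H-1,3-dioxin-4-one | CC1=C(I)C(=O)OC(C)(C)O1 | intermediate
15 | (2,2,6-trimethyl-4-oxo-1,3-dioxin-5-yl)magnesium chloride | CC1=C([Mg]Cl)C(=O)OC(C)(C)O1 | intermediate
16 | C9 carbinol bearing the dioxinone at C10 (8,9-anti) | COc1ccc(COCC[C@@H](c2cc(C)co2)[C@H](O[Si](CC)(CC)CC)[C@H](O)C2=C(C)OC(C)(C)OC2=O)cc1 | intermediate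
17 | 9-OTBS ether of 16 | COc1ccc(COCC[C@@H](c2cc(C)co2)[C@H](O[Si](CC)(CC)CC)[C@H](O[Si](C)(C)C(C)(C)C)C2=C(C)OC(C)(C)OC2=O)cc1 | intermediate
18 | 2,5-dimethoxy-2,5-dihydrofuran (C6 ketal, C3 acetal) | COc1ccc(COCC[C@@H](C2(OC)C=C(C)C(OC)O2)[C@H](O[Si](CC)(CC)CC)[C@H](O[Si](C)(C)C(C)(C)C)C2=C(C)OC(C)(C)OC2=O)cc1 | intermediate
19 | acylketene | COc1ccc(COCC[C@@H](C2(OC)C=C(C)C(OC)O2)[C@H](O[Si](CC)(CC)CC)[C@H](O[Si](C)(C)C(C)(C)C)C(=C=O)C(C)=O)cc1 | intermediate
20 | methyl β-keto ester | COc1ccc(COCC[C@@H](C2(OC)C=C(C)C(OC)O2)[C@H](O[Si](CC)(CC)CC)[C@H](O[Si](C)(C)C(C)(C)C)C(C(C)=O)C(=O)OC)cc1 | intermediate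
21 | β-keto ester trimethylsilyl enol ether | COc1ccc(COCC[C@@H](C2(OC)C=C(C)C(OC)O2)[C@H](O[Si](CC)(CC)CC)[C@H](O[Si](C)(C)C(C)(C)C)C(C(=O)OC)=C(C)O[Si](C)(C)C)cc1 | intermediate
22 | spirocyclic methyl ketone (C6–C10 bond made) | COC(=O)[C@]1(C(C)=O)[C@]2(C=C(C)C(OC)O2)[C@H](CCOCc2ccc(OC)cc2)[C@H](O[Si](CC)(CC)CC)[C@@H]1O[Si](C)(C)C(C)(C)C | intermediate
23 | oxa-bridged tricyclic β-keto ester | COC(=O)[C@]12C(=O)C[C@H]3O[C@@]1(C=C3C)[C@H](CCOCc1ccc(OC)cc1)[C@H](O[Si](CC)(CC)CC)[C@@H]2O[Si](C)(C)C(C)(C)C | intermediate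
24 | trans-fused bicyclo[5.3.0] 2,4-dien-1-one with C6–OTMS | COC(=O)[C@]12C(=O)C=CC(C)=C[C@]1(O[Si](C)(C)C)[C@H](CCOCc1ccc(OC)cc1)[C@H](O[Si](CC)(CC)CC)[C@@H]2O[Si](C)(C)C(C)(C)C | intermediate
25 | (1S)-dienol | COC(=O)[C@]12[C@@H](O)C=CC(C)=C[C@]1(O[Si](C)(C)C)[C@H](CCOCc1ccc(OC)cc1)[C@H](O[Si](CC)(CC)CC)[C@@H]2O[Si](C)(C)C(C)(C)C | intermediate
26 | cis-2,3-epoxy-1-ol | COC(=O)[C@]12[C@@H](O)[C@H]3O[C@H]3C(C)=C[C@]1(O[Si](C)(C)C)[C@H](CCOCc1ccc(OC)cc1)[C@H](O[Si](CC)(CC)CC)[C@@H]2O[Si](C)(C)C(C)(C)C | intermediate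
27 | fragmentation precursor (C1 mesylate, C6–OTMS) | COC(=O)[C@]12[C@@H](OS(C)(=O)=O)[C@H]3O[C@H]3/C(C)=C\[C@]1(O[Si](C)(C)C)[C@H](CCOCc1ccc(OC)cc1)[C@H](O[Si](CC)(CC)CC)[C@@H]2O[Si](C)(C)C(C)(C)C | intermediate
28 | tetrabutylammonium C6 alkoxide | CCCC[N+](CCCC)(CCCC)CCCC.COC(=O)[C@]12[C@@H](OS(C)(=O)=O)[C@H]3O[C@H]3C(C)=C[C@]1([O-])[C@H](CCOCc1ccc(OC)cc1)[C@H](O[Si](CC)(CC)CC)[C@@H]2O[Si](C)(C)C(C)(C)C | intermediate
29 | ten-membered 6-oxo-4-ene (C2–C3 epoxide, C1=C10 enoate) | COC(=O)/C1=C/[C@H]2O[C@H]2/C(C)=C\C(=O)[C@H](CCOCc2ccc(OC)cc2)[C@H](O[Si](CC)(CC)CC)[C@@H]1O[Si](C)(C)C(C)(C)C | intermediate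
30 | 8-hydroxy-6-ketone | COC(=O)/C1=C/[C@H]2O[C@H]2/C(C)=C\C(=O)[C@H](CCOCc2ccc(OC)cc2)[C@H](O)[C@@H]1O[Si](C)(C)C(C)(C)C | intermediate
31 | methyl angelate | C/C=C(/C)C(=O)OC | starting material
32 | (Z)-2-methylbut-2-en-1-ol | C/C=C(/C)CO | intermediate
33 | (2R,3S)-2,3-epoxy-2-methylbutan-1-ol | OC[C@@]1(C)O[C@H]1C | intermediate
34 | (2S,3S)-2,3-epoxy-2-methylbutanal | O=C[C@@]1(C)O[C@H]1C | intermediate
35 | C8 hemiacetal of 30 and 34 | COC(=O)/C1=C/[C@H]2O[C@H]2/C(C)=C\C(=O)[C@H](CCOCc2ccc(OC)cc2)[C@H](OC(O)[C@@]2(C)O[C@H]2C)[C@@H]1O[Si](C)(C)C(C)(C)C | intermediate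
36 | (6R)-alcohol carrying the C8 epoxyangelate | COC(=O)/C1=C/[C@H]2O[C@H]2/C(C)=C\[C@@H](O)[C@H](CCOCc2ccc(OC)cc2)[C@H](OC(=O)[C@@]2(C)O[C@H]2C)[C@@H]1O[Si](C)(C)C(C)(C)C | intermediate
37 | 4,5-epoxy-6-ol | COC(=O)/C1=C/[C@H]2O[C@H]2[C@]2(C)O[C@@H]2[C@@H](O)[C@H](CCOCc2ccc(OC)cc2)[C@H](OC(=O)[C@@]2(C)O[C@H]2C)[C@@H]1O[Si](C)(C)C(C)(C)C | intermediate
38 | 6,12-diol | COC(=O)/C1=C/[C@H]2O[C@H]2[C@]2(C)O[C@@H]2[C@@H](O)[C@H](CCO)[C@H](OC(=O)[C@@]2(C)O[C@H]2C)[C@@H]1O[Si](C)(C)C(C)(C)C | intermediate
39 | γ-lactol | C1C(O)O[C@H]2[C@H]1[C@H](OC(=O)[C@@]1(C)O[C@H]1C)[C@H](O[Si](C)(C)C(C)(C)C)/C(C(=O)OC)=C\[C@H]1O[C@H]1[C@]1(C)O[C@H]21 | intermediate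
40 | trans-fused 6,12-γ-lactone | C1C(=O)O[C@H]2[C@H]1[C@H](OC(=O)[C@@]1(C)O[C@H]1C)[C@H](O[Si](C)(C)C(C)(C)C)/C(C(=O)OC)=C\[C@H]1O[C@H]1[C@]1(C)O[C@H]21 | intermediate
41 | C11 (dimethylamino)methyl lactone | CN(C)CC1C(=O)O[C@H]2[C@H]1[C@H](OC(=O)[C@@]1(C)O[C@H]1C)[C@H](O[Si](C)(C)C(C)(C)C)/C(C(=O)OC)=C\[C@H]1O[C@H]1[C@]1(C)O[C@H]21 | intermediate
42 | methiodide of 41 | C[N+](C)(C)CC1C(=O)O[C@H]2[C@H]1[C@H](OC(=O)[C@@]1(C)O[C@H]1C)[C@H](O[Si](C)(C)C(C)(C)C)/C(C(=O)OC)=C\[C@H]1O[C@H]1[C@]1(C)O[C@H]21.[I-] | intermediate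
43 | α-methylene-γ-lactone with 9-OTBS | C=C1C(=O)O[C@H]2[C@H]1[C@H](OC(=O)[C@@]1(C)O[C@H]1C)[C@H](O[Si](C)(C)C(C)(C)C)/C(C(=O)OC)=C\[C@H]1O[C@H]1[C@]1(C)O[C@H]21 | intermediate
44 | C9 alcohol | C=C1C(=O)O[C@H]2[C@H]1[C@H](OC(=O)[C@@]1(C)O[C@H]1C)[C@H](O)/C(C(=O)OC)=C\[C@H]1O[C@H]1[C@]1(C)O[C@H]21 | intermediate
45 | CNP0077535.3 | C=C1C(=O)O[C@H]2[C@H]1[C@H](OC(=O)[C@@]1(C)O[C@H]1C)[C@H](OC(C)=O)/C(C(=O)OC)=C\[C@H]1O[C@H]1[C@]1(C)O[C@H]21 | target

Total step count: 29. Longest linear sequence: 25 steps (1–7, 9–19, 23–29).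

**Steps most likely to fail**

Step 18. The seven-membered ring may not reach the conformer in which C1–OMs is antiperiplanar to C6–C10. The alkoxide would then live long enough for silyl migration, loss of O8 from the product, or decomposition of the mesylate. The fallback separates bond cleavage from elimination and sets out from 26. Acetylation (Ac2O, DMAP) gives the C1 acetate F1, which has a poorer and more stable leaving group. TBAF with t-BuOH in THF at −78 °C frees O6, and retro-aldol cleavage with protonation of the ester enolate gives the ten-membered β-acetoxy ester F2. DBU in toluene at 0 °C then removes acetic acid by E1cB on the ring itself and returns to 29.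

Step 13. Proton loss from the C6 oxocarbenium ion at C7–H, followed by re-aromatisation, may outrun the formation of the bond between two fully substituted carbons. The second closure may also go to C5 instead of C3, or the facial control at C6 may be poor. The fallback makes the same two bonds on the intact furan by a cationic cycloaddition and sets out from 12. A BF3·OEt2 Mukaiyama aldol reaction with methyl 2-chloro-3-(trimethylsilyloxy)but-2-enoate F3 (from methyl 2-chloroacetoacetate, TMSCl, Et3N) gives the Felkin chloro aldol F4. TBSOTf/2,6-lutidine gives its 9-OTBS ether F5. Et3N in (CF3)2CHOH then generates the oxyallyl cation for a Föhlisch-type intramolecular furan (4+3) cycloaddition, which comes back to the route at 23.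

Step 23. Hemiacetal formation with the hindered epoxy aldehyde may be slow, the ring may resist the bicyclic hydride-transfer transition state, or divalent samarium may reduce the vinyl oxirane. The fallback separates reduction from acylation and sets out from 30. Evans–Saksena reduction (Me4NBH(OAc)3, MeCN/AcOH, −30 °C) gives the 6,8-anti diol F6. TESCl/imidazole at −40 °C silylates the more accessible allylic O6 to give the 6-OTES ether F7. Pinnick oxidation of 34 gives (2S,3S)-epoxyangelic acid F8. Yamaguchi esterification of F7 with F8 gives the 6-OTES C8 ester F9, and Et3N·3HF returns to 36.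

**Further compounds**

F1 | step 18 | C1 acetate analogue of 27 | COC(=O)[C@]12[C@@H](OC(C)=O)[C@H]3O[C@H]3C(C)=C[C@]1(O[Si](C)(C)C)[C@H](CCOCc1ccc(OC)cc1)[C@H](O[Si](CC)(CC)CC)[C@@H]2O[Si](C)(C)C(C)(C)C
F2 | step 18 | ten-membered β-acetoxy ester (C10–H) | COC(=O)C1[C@@H](OC(C)=O)[C@H]2O[C@H]2/C(C)=C\C(=O)[C@H](CCOCc2ccc(OC)cc2)[C@H](O[Si](CC)(CC)CC)[C@@H]1O[Si](C)(C)C(C)(C)C
F3 | step 13 | methyl 2-chloro-3-(trimethylsilyloxy)but-2-enoate | COC(=O)C(Cl)=C(C)O[Si](C)(C)C
F4 | step 13 | C10 chloro aldol | COc1ccc(COCC[C@@H](c2cc(C)co2)[C@H](O[Si](CC)(CC)CC)[C@H](O)C(Cl)(C(C)=O)C(=O)OC)cc1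
F5 | step 13 | 9-OTBS ether of the chloro aldol | COc1ccc(COCC[C@@H](c2cc(C)co2)[C@H](O[Si](CC)(CC)CC)[C@H](O[Si](C)(C)C(C)(C)C)C(Cl)(C(C)=O)C(=O)OC)cc1
F6 | step 23 | 6,8-anti diol | COC(=O)/C1=C/[C@H]2O[C@H]2/C(C)=C\[C@@H](O)[C@H](CCOCc2ccc(OC)cc2)[C@H](O)[C@@H]1O[Si](C)(C)C(C)(C)C
F7 | step 23 | 6-OTES ether of the diol | COC(=O)/C1=C/[C@H]2O[C@H]2/C(C)=C\[C@@H](O[Si](CC)(CC)CC)[C@H](CCOCc2ccc(OC)cc2)[C@H](O)[C@@H]1O[Si](C)(C)C(C)(C)C
F8 | step 23 | (2S,3S)-epoxyangelic acid | OC(=O)[C@@]1(C)O[C@H]1C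
F9 | step 23 | 6-OTES C8 epoxyangelate | COC(=O)/C1=C/[C@H]2O[C@H]2/C(C)=C\[C@@H](O[Si](CC)(CC)CC)[C@H](CCOCc2ccc(OC)cc2)[C@H](OC(=O)[C@@]2(C)O[C@H]2C)[C@@H]1O[Si](C)(C)C(C)(C)C
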